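## Retrosynthetic overview

1. The butenolide comes from a 3-alkylfuran by late C–H borylation and oxidation; the C9–C11 bond comes from a B-alkyl Suzuki coupling of a ring B enol triflate with a 2-(furan-3-yl)ethyl borane.
2. The C2 and C6 carbinols come from ketones by thermodynamically controlled electron-transfer reductions; the C4 quaternary centre comes from α-face conjugate methylation of a ring A enone.
3. Key step: a catalytic enantioselective Diels–Alder reaction of 2,6-dimethyl-1,4-benzoquinone (ring B with both methyls and the C6/C9 oxygens) with a 2-silyloxy diene (C1–C4 and C19). It sets C10, and every other stereocentre is relayed from it.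
4. Ring order: ring B is bought as the quinone, ring A is closed in the cycloaddition, and the butenolide ring is unveiled last.

Assumption: the (R)-diphenylprolinol-derived oxazaborolidinium catalyst is taken to give the 10S adduct drawn (the mirror-image catalyst would be used if the facial sense were opposite); atom labels follow labdane numbering (C1–C10 decalin, C19 = CH2O on C4, C11–C16 side chain), and β is the face of the C10 methyl.

## Route

Step 1
Reactants: 1 2-(benzyloxy)acetaldehyde; 2 acetonylidenetriphenylphosphorane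
Product: 3 (3E)-5-(benzyloxy)pent-3-en-2-one
Conditions: CH2Cl2, 23 °C
Reagents that add atoms: none
Why: Wittig olefination with a stabilised acyl ylide is reliably E-selective and gives the γ-benzyloxy enone in one operation.

Step 2
Reactants: 3 (3E)-5-(benzyloxy)pent-3-en-2-one
Product: 4 (3E)-5-benzyloxy-2-(triisopropylsilyloxy)penta-1,3-diene
Conditions: i-Pr3SiOTf, Et3N, CH2Cl2, 0 °C
Reagents that add atoms: triisopropylsilyl trifluoromethanesulfonate, CC(C)[Si](C(C)C)(C(C)C)OS(=O)(=O)C(F)(F)F
Why: Soft enolisation (silyl triflate and amine) removes a methyl α′-proton and gives the cross-conjugated 2-silyloxy diene with the E alkene intact; the bulky silyl group lets the enol ether survive the later basic, reductive and aqueous steps.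

Step 3
Reactants: 4 (3E)-5-benzyloxy-2-(triisopropylsilyloxy)penta-1,3-diene; 5 2,6-dimethyl-1,4-benzoquinone
Product: 6 cis-fused cycloadduct (10S; 10β-CH3; 5β-H; 4α-CH2OBn)
Conditions: (R)-o-tolyl oxazaborolidine from (R)-α,α-diphenylprolinol, protonated with Tf2NH (20 mol %), CH2Cl2, −78 → −40 °C
Reagents that add atoms: none
Why: Catalytic enantioselective quinone Diels–Alder reaction in which the chiral boron cation binds the unhindered C6 carbonyl, the nucleophilic CH2 terminus of the diene bonds to the methyl-bearing β-carbon (C10) and the substituted terminus to C5, and endo approach to one enantiotopic face sets C10 (S) with cis H5 and an all-cis C4 substituent (C5 is corrected in step 4, C4 is erased in step 9).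

Step 4
Reactants: 6 cis-fused cycloadduct
Product: 7 trans-fused enedione (5α-H)
Conditions: DBU (0.2 equiv), CH2Cl2, 23 °C
Reagents that add atoms: none
Why: Base-mediated epimerisation through the C5 enolate (the only enolisable position; aromatisation is blocked by the angular methyl) gives the thermodynamically preferred trans-fused isomer, in which the C4–CH2OBn and C5–C6 bonds become diequatorial; C10 is untouched.

Step 5
Reactants: 7 trans-fused enedione
Product: 9 C9 enol triflate with C6 ketone, via lithium enolate 8 (not isolated)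
Conditions: LiBH(s-Bu)3 (1.05 equiv), THF, −78 °C; then PhNTf2, −78 → 0 °C; NH4Cl quench
Reagents that add atoms: N-phenylbis(trifluoromethanesulfonimide), O=S(=O)(N(c1ccccc1)S(=O)(=O)C(F)(F)F)C(F)(F)F
Why: Conjugate hydride addition of the bulky borohydride at the unsubstituted β-carbon C7 of the enedione generates the C8=C9 enolate regiospecifically, and this is O-sulfonylated in situ (reductive enolate trapping, enol triflate formation) while the C6 ketone is left in place.

Step 6
Reactants: 10 furan-3-carbaldehyde
Product: 11 3-ethenylfuran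
Conditions: Ph3PCH3Br, KOt-Bu, Et2O, 0 → 23 °C; used as a distilled ethereal solution
Reagents that add atoms: methyltriphenylphosphonium bromide, C[P+](c1ccccc1)(c1ccccc1)c1ccccc1.[Br-]
Why: Wittig methylenation of an aromatic aldehyde is a standard, high-yielding route to the volatile vinylfuran.

Step 7
Reactants: 9 C9 enol triflate; 11 3-ethenylfuran
Product: 13 C9 furylethyl 6-ketone, via B-alkyl borane 12 (not isolated)
Conditions: 11, 9-BBN-H, THF, 0 → 23 °C; then 9, PdCl2(dppf) (5 mol %), AsPh3, Cs2CO3, DMF/THF/H2O, 23 °C
Reagents that add atoms: none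
Why: Anti-Markovnikov hydroboration of the vinyl group followed by B-alkyl Suzuki–Miyaura coupling with the hindered cyclohexenyl triflate forms the C9–C11 bond and fixes the tetrasubstituted C8=C9 alkene; the mild carbonate base at room temperature avoids migration of the β,γ-alkene into conjugation with the C6 ketone.

Step 8
Reactants: 13 C9 furylethyl 6-ketone
Product: 14 6α-alcohol
Conditions: SmI2 (2.5 equiv), H2O, Et3N, THF, 0 °C
Reagents that add atoms: none
Why: Single-electron (ketyl) reduction by divalent samarium is thermodynamically controlled and gives the equatorial 6α-alcohol (the axial 6β-epimer is syn-axial to the C10 methyl) without touching the benzyl ether, silyl enol ether, furan or alkene; it is done now because a C6 ketone next to the ring A enone of step 9 would make C5–H a vinylogous 1,3-diketone proton.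

Step 9
Reactants: 14 6α-alcohol
Product: 15 ring A enone (C2 ketone; C3=C4)
Conditions: Pd(OAc)2 (1.2 equiv), MeCN, 40 °C
Reagents that add atoms: none
Why: Saegusa–Ito oxidation, in which the palladium enolate formed from the silyl enol ether can only undergo β-hydride elimination toward C4–H, so the enone is formed regiospecifically with C4 becoming trigonal.

Step 10
Reactants: 15 ring A enone
Product: 17 C4-quaternary 2-ketone (4α-CH3; 4β-CH2OBn), via bis-silyl intermediate 16 (not isolated)
Conditions: Me2CuLi (3 equiv, from MeLi and CuI), Me3SiCl (5 equiv), THF, −78 → −30 °C; then 10% aq. citric acid, 0 °C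
Reagents that add atoms: lithium dimethylcuprate, [Li+].C[Cu-]C (made in the flask from methyllithium, [Li]C, and CuI)
Why: Chlorosilane-accelerated Gilman cuprate conjugate addition to the β,β-disubstituted enone takes place on the α face of the trans-fused decalin, anti to the syn-axial C10 methyl (the same facial sense as C4 enolate alkylations in 10β-methyl decalins), so the new methyl is 4α and the CH2OBn group becomes the axial 4β (C19) substituent.

Step 11
Reactants: 17 C4-quaternary 2-ketone
Product: 18 furan triol (2α,6α,19-triol)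
Conditions: Li (excess), NH3(l)/THF, t-BuOH, −78 → −33 °C; then solid NH4Cl
Reagents that add atoms: none
Why: Dissolving-metal reduction gives the thermodynamically more stable equatorial 2α-alcohol (the axial epimer would be syn-axial to both the C10 methyl and the C4 CH2O group), and the same conditions cleave the benzyl ether while the furan and the isolated tetrasubstituted alkene are inert.

Step 12
Reactants: 18 furan triol
Product: 20 target butenolide, via tetraboryl intermediate 19 (not isolated)
Conditions: HBpin (2.5 equiv), B2pin2 (1.1 equiv), [Ir(OMe)(cod)]2 (3 mol %), 4,4′-di-tert-butyl-2,2′-bipyridine, THF, 50 °C; then 30% H2O2, aq. NaHCO3, 0 °C; then Et3N, 23 °C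
Reagents that add atoms: hydrogen peroxide, OO
Why: Sterically controlled iridium-catalysed C–H borylation of the 3-substituted furan occurs at the free α-position remote from the side chain (C15) with the hydroxyls masked in situ as pinacol borates, and oxidation of the furyl boronate gives the 2-hydroxyfuran, which tautomerises (amine) to the conjugated 4-substituted furan-2(5H)-one without affecting the hindered C8=C9 alkene.

## Compound list

1 | 2-(benzyloxy)acetaldehyde | O=CCOCc1ccccc1 | starting material
2 | acetonylidenetriphenylphosphorane (1-(triphenylphosphoranylidene)propan-2-one) | CC(=O)C=P(c1ccccc1)(c1ccccc1)c1ccccc1 | starting material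
3 | (3E)-5-(benzyloxy)pent-3-en-2-one | CC(=O)/C=C/COCc1ccccc1 | intermediate
4 | (3E)-5-benzyloxy-2-(triisopropylsilyloxy)penta-1,3-diene | C=C(O[Si](C(C)C)(C(C)C)C(C)C)/C=C/COCc1ccccc1 | intermediate
5 | 2,6-dimethyl-1,4-benzoquinone | CC1=CC(=O)C=C(C)C1=O | starting material
6 | cis-fused cycloadduct: ring A C1H2–C2(OTIPS)=C3H–C4H(α-CH2OBn), ring B C6(=O)–C7H=C8(CH3)–C9(=O), 10β-CH3, 5β-H, 10S | CC=1C(=O)[C@@]2(C)CC(O[Si](C(C)C)(C(C)C)C(C)C)=C[C@@H](COCc3ccccc3)[C@H]2C(=O)C=1 | intermediate
7 | trans-fused enedione: C5 epimer of 6 (5α-H, 10β-CH3, 4α-CH2OBn) | CC=1C(=O)[C@@]2(C)CC(O[Si](C(C)C)(C(C)C)C(C)C)=C[C@@H](COCc3ccccc3)[C@@H]2C(=O)C=1 | intermediate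
8 | lithium C8=C9 enolate (C9–OLi, C7H2, C6 ketone) of the 7,8-dihydro form of 7 | CC1=C(O[Li])[C@@]2(C)CC(O[Si](C(C)C)(C(C)C)C(C)C)=C[C@@H](COCc3ccccc3)[C@@H]2C(=O)C1 | intermediate (not isolated)
9 | C9 enol triflate: 9-(trifluoromethanesulfonyloxy)-8-methyl-Δ8, C6 ketone, ring A as in 7 | CC1=C(OS(=O)(=O)C(F)(F)F)[C@@]2(C)CC(O[Si](C(C)C)(C(C)C)C(C)C)=C[C@@H](COCc3ccccc3)[C@@H]2C(=O)C1 | intermediate
10 | furan-3-carbaldehyde | O=Cc1ccoc1 | starting material
11 | 3-ethenylfuran | C=Cc1ccoc1 | intermediate
12 | 9-[2-(furan-3-yl)ethyl]-9-borabicyclo[3.3.1]nonane | C(Cc1ccoc1)B1C2CCCC1CCC2 | intermediate (not isolated)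
13 | C9 furylethyl 6-ketone: 9-[2-(furan-3-yl)ethyl]-8-methyl-Δ8, C6 ketone, 2-OTIPS Δ2 enol ether, 4α-CH2OBn, 5α-H, 10β-CH3 | CC1=C(CCc3ccoc3)[C@@]2(C)CC(O[Si](C(C)C)(C(C)C)C(C)C)=C[C@@H](COCc4ccccc4)[C@@H]2C(=O)C1 | intermediate
14 | 6α-alcohol of 13 (6β-H) | CC1=C(CCc3ccoc3)[C@@]2(C)CC(O[Si](C(C)C)(C(C)C)C(C)C)=C[C@@H](COCc4ccccc4)[C@@H]2[C@@H](O)C1 | intermediate
15 | ring A enone: C2 ketone, C3=C4 bearing CH2OBn on C4, 6α-OH, 5α-H, 10β-CH3 | CC1=C(CCc3ccoc3)[C@@]2(C)CC(=O)C=C(COCc4ccccc4)[C@@H]2[C@@H](O)C1 | intermediate
16 | bis(trimethylsilyl) intermediate: C2(OSiMe3)=C3 enol ether, 6α-OSiMe3, 4α-CH3, 4β-CH2OBn | CC1=C(CCc3ccoc3)[C@@]2(C)CC(O[Si](C)(C)C)=C[C@](C)(COCc4ccccc4)[C@@H]2[C@@H](O[Si](C)(C)C)C1 | intermediate (not isolated)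
17 | C4-quaternary 2-ketone: 4α-CH3, 4β-CH2OBn, 6α-OH, 5α-H, 10β-CH3, furylethyl at C9 | CC1=C(CCc3ccoc3)[C@@]2(C)CC(=O)C[C@](C)(COCc4ccccc4)[C@@H]2[C@@H](O)C1 | intermediate
18 | 15,16-epoxylabda-8,13(16),14-triene-2α,6α,19-triol | CC1=C(CCc3ccoc3)[C@@]2(C)C[C@@H](O)C[C@](C)(CO)[C@@H]2[C@@H](O)C1 | intermediate
19 | 2,6,19-tris(O-pinacolboryl) ether of 18 carrying a pinacolboryl group at furan C15 (the α-carbon remote from the side chain) | CC1=C(CCc3coc(B4OC(C)(C)C(C)(C)O4)c3)[C@@]2(C)C[C@@H](OB5OC(C)(C)C(C)(C)O5)C[C@](C)(COB6OC(C)(C)C(C)(C)O6)[C@@H]2[C@@H](OB7OC(C)(C)C(C)(C)O7)C1 | intermediate (not isolated)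
20 | (2R,4S,5R,6S,10S)-2α,6α,19-trihydroxylabda-8,13-dien-15,16-olide | CC1=C(CCC2=CC(=O)OC2)[C@@]2(C)C[C@@H](O)C[C@](C)(CO)[C@@H]2[C@@H](O)C1 | target

## Step count and risks

Total step count: 12. Longest linear sequence: 11 steps (steps 1–5 and 7–12, from 1 and 2 to 20); step 6 is a one-step branch.

The three steps most likely to fail:

**Step 3 (enantioselective quinone Diels–Alder).** The catalyst may give insufficient enantiomeric excess with this 1-substituted silyloxy diene. Fallback, setting out from 4 and 5 and coming back at 7: the cycloaddition is run without chiral control (toluene, 80 °C, or Me2AlCl at −78 °C), which gives the racemic cis adduct, that is 6 together with its mirror image, the enantiomeric cis cycloadduct F1. DBU epimerisation as in step 4 then gives racemic trans material, 7 together with the enantiomeric trans-fused enedione F2. Preparative chromatography on a chiral stationary phase (supercritical CO2) delivers 7 as a single enantiomer.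

**Step 5 (conjugate reduction and triflation).** The borohydride may attack the C6 carbonyl directly, or the enolate may equilibrate before trapping. Fallback, setting out from 7 and coming back at 9: the enedione alkene is reduced with zinc (Zn dust, AcOH/THF, 0 °C) to the saturated 6,9-diketone F3 (either C8 epimer serves). Kinetic deprotonation at the unhindered C7 methylene with LiN(i-Pr)2 in the presence of Me3SiCl masks the C6 ketone as the C6 trimethylsilyl enol ether F4. KN(SiMe3)2 then removes the only remaining α-proton of the C9 ketone (C8–H), and PhNTf2 gives the silyloxy dienyl triflate F5. Mild aqueous acid hydrolyses the silyl enol ether with protonation at C7 and returns 9.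

**Step 10 (conjugate methylation at C4).** The hindered β,β-disubstituted enone may react sluggishly, or with poor facial selectivity. Fallback, setting out from 15 and coming back at 18: Corey–Chaykovsky cyclopropanation with dimethylsulfoxonium methylide (Me3S(O)I, NaH, DMSO, 23 °C) gives the α-face cyclopropyl ketone F6. The ylide adds reversibly, and a cyclopropane fused on the β face would clash with the syn-axial C10 methyl. Under the Li/NH3 conditions of step 11, with ethanol as proton source, the exocyclic cyclopropane bond C3–CH2 (the one that overlaps with the carbonyl π system) is cleaved to leave the 4α-methyl group. The liberated C2 ketone is reduced on to the 2α-alcohol and the benzyl ether is cleaved, which gives 18.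

## Further compounds

F1 | step 3 | enantiomeric cis cycloadduct (mirror image of 6) | CC=1C(=O)[C@]2(C)CC(O[Si](C(C)C)(C(C)C)C(C)C)=C[C@H](COCc3ccccc3)[C@@H]2C(=O)C=1
F2 | step 3 | enantiomeric trans-fused enedione (mirror image of 7) | CC=1C(=O)[C@]2(C)CC(O[Si](C(C)C)(C(C)C)C(C)C)=C[C@H](COCc3ccccc3)[C@H]2C(=O)C=1
F3 | step 5 | saturated 6,9-diketone (7,8-dihydro-7; 8α-CH3 shown) | C[C@H]1C(=O)[C@@]2(C)CC(O[Si](C(C)C)(C(C)C)C(C)C)=C[C@@H](COCc3ccccc3)[C@@H]2C(=O)C1
F4 | step 5 | C6 trimethylsilyl enol ether (C6=C7) of F3 with the C9 ketone free | C[C@H]1C(=O)[C@@]2(C)CC(O[Si](C(C)C)(C(C)C)C(C)C)=C[C@@H](COCc3ccccc3)[C@@H]2C(O[Si](C)(C)C)=C1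
F5 | step 5 | silyloxy dienyl triflate: C6(OSiMe3)=C7 and C8=C9(OTf) | CC1=C(OS(=O)(=O)C(F)(F)F)[C@@]2(C)CC(O[Si](C(C)C)(C(C)C)C(C)C)=C[C@@H](COCc3ccccc3)[C@@H]2C(O[Si](C)(C)C)=C1
F6 | step 10 | α-face cyclopropyl ketone: 3α,4α-methylene, C2 ketone, 4β-CH2OBn, 6α-OH | CC1=C(CCc4ccoc4)[C@@]2(C)CC(=O)[C@H]3C[C@@]3(COCc5ccccc5)[C@@H]2[C@@H](O)C1
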